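**Retrosynthetic overview**
1. Target 6 opens in one disconnection to the acyclic hydroperoxide 3, by undoing C18–Cl, the C13–C17 ring bond and the C14–O oxirane bond (anti additions across the 17Z- and 13E-alkenes).
2. Hydroperoxide ester 3 comes from the acid 2 by methylation, and 2 from eicosapentaenoic acid 1 by 15-lipoxygenation, which sets C15, the only stereocentre brought in.
3. C13, C14, C17 and C18 are all relayed from C15 and from the 13E/17Z alkene geometries in the cascade.
4. Ring order, all in one flask: oxirane first (O–O heterolysis with 13-ene participation), cyclopentane second (5-exo capture of the epoxy-allyl cation by the 17Z-ene), then chloride closes at C18.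

Assumption: fatty-acid numbering is used (ester carbonyl = C1); read this way the target is 5Z,8Z,11Z and 13S,14R,15S,17R,18S, with the C13 chain trans to the oxirane oxygen and trans to the C17 side chain.

**Route**

Step 1
Reactants: 1 (5Z,8Z,11Z,14Z,17Z)-icosa-5,8,11,14,17-pentaenoic acid (EPA)
Product: 2 (5Z,8Z,11Z,13E,15S,17Z)-15-hydroperoxyicosa-5,8,11,13,17-pentaenoic acid
Conditions: soybean lipoxygenase-1 (cat.), O2 (1 atm, sparged), 0.1 M borate buffer pH 9.0, 0–4 °C, ca. 20 min, followed at 234 nm; then pH 4 (citric acid), Et2O extraction, cold
Reagents that add atoms: dioxygen O=O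
Why: Lipoxygenase dioxygenation (enzymatic ene-type C–H oxygenation): the non-haem iron abstracts the pro-S hydrogen of bis-allylic C13 and O2 is delivered antarafacially to C15, which sets C15 as S (typically ≥95% ee) and moves the 14Z-alkene to 13E in conjugation with the 11Z-alkene.

Step 2
Reactants: 2 (5Z,8Z,11Z,13E,15S,17Z)-15-hydroperoxyicosa-5,8,11,13,17-pentaenoic acid
Product: 3 methyl (5Z,8Z,11Z,13E,15S,17Z)-15-hydroperoxyicosa-5,8,11,13,17-pentaenoate
Conditions: CH2N2 (slight excess), Et2O–MeOH 9:1, 0 °C, 1–2 min; N2 stream, cold
Reagents that add atoms: diazomethane C=[N+]=[N-]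
Why: Carboxylic acid O-methylation with diazomethane (proton transfer, then SN2 on methyldiazonium); the much less acidic OOH group is not methylated in minutes at 0 °C, and no stereocentre or alkene is touched.

Step 3
Reactants: 3 methyl (5Z,8Z,11Z,13E,15S,17Z)-15-hydroperoxyicosa-5,8,11,13,17-pentaenoate
Product: 6 methyl (5Z,8Z,11Z)-12-[(1R,2S,3R,5S)-3-[(1S)-1-chloropropyl]-6-oxabicyclo[3.1.0]hexan-2-yl]dodeca-5,8,11-trienoate, via peroxy mesylate 4 (not isolated), via epoxy-allyl cation 5 (not isolated)
Conditions: MsCl (1.1 equiv), then i-Pr2NEt (1.05 equiv, added last and slowly), CH2Cl2 (0.01 M), Ar, dark, −78 → −20 °C; cold aq NaHCO3; Et3N-deactivated SiO2, then HPLC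
Reagents that add atoms: methanesulfonyl chloride CS(=O)(=O)Cl
Why: Proposed new method: O-sulfonylation of the outer peroxide oxygen gives peroxy mesylate 4, whose O–O bond heterolyses with participation of the 13E-alkene (3-exo attack of C14 on the inner oxygen, C15 retained) to give the cis-epoxy allyl cation 5 (charge over C11–C13), which is captured 5-exo at C17 by the 17Z-alkene while chloride from the i-Pr2NEt·HCl ion pair made in the same flask closes at C18; both additions are antiperiplanar (Stork–Eschenmoser type), so only the cis-oxirane rotamer can ring-close (14R), the 13E geometry puts the C13 chain trans to the oxirane (13S), the envelope with the C17 side chain trans to the C13 chain gives 17R, anti addition across the Z-alkene gives 18S, and the 11Z-alkene survives as the untouched end of the allyl cation; the closest known reaction types are the heterolysis of peroxy sulfonates of dienyl hydroperoxides to epoxy-allyl cations (the biomimetic hydroperoxide-to-leukotriene-A-epoxide conversion, where a base then removes a proton) and cation–alkene cyclisation with halide termination (Prins/polyene type).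

**Compound list**
1 | (5Z,8Z,11Z,14Z,17Z)-icosa-5,8,11,14,17-pentaenoic acid (EPA) | CC/C=C\C/C=C\C/C=C\C/C=C\C/C=C\CCCC(=O)O | starting material
2 | (5Z,8Z,11Z,13E,15S,17Z)-15-hydroperoxyicosa-5,8,11,13,17-pentaenoic acid | CC/C=C\C[C@H](OO)/C=C/C=C\C/C=C\C/C=C\CCCC(=O)O | intermediate
3 | methyl (5Z,8Z,11Z,13E,15S,17Z)-15-hydroperoxyicosa-5,8,11,13,17-pentaenoate | CC/C=C\C[C@H](OO)/C=C/C=C\C/C=C\C/C=C\CCCC(=O)OC | intermediate
4 | methyl (5Z,8Z,11Z,13E,15S,17Z)-15-[(methanesulfonyl)peroxy]icosa-5,8,11,13,17-pentaenoate (peroxy mesylate) | CC/C=C\C[C@H](OOS(C)(=O)=O)/C=C/C=C\C/C=C\C/C=C\CCCC(=O)OC | intermediate (not isolated)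
5 | (14R,15S)-cis-14,15-epoxy allyl cation of the methyl icosa-5Z,8Z,11Z,17Z-tetraenoate chain (charge over C11–C13; ion pair with mesylate/chloride) | CC/C=C\C[C@@H]1O[C@@H]1[CH+]/C=C\C/C=C\C/C=C\CCCC(=O)OC | intermediate (not isolated)
6 | methyl (5Z,8Z,11Z)-12-[(1R,2S,3R,5S)-3-[(1S)-1-chloropropyl]-6-oxabicyclo[3.1.0]hexan-2-yl]dodeca-5,8,11-trienoate | CC[C@H](Cl)[C@@H]1C[C@@H]2O[C@@H]2[C@H]1/C=C\C/C=C\C/C=C\CCCC(=O)OC | target

**Totals**
Total step count: 3. Longest linear sequence: 3.

**Steps most likely to fail, with fallbacks**

Step 3 is by far the most uncertain, and a low yield with HPLC separation should be expected. The cascade is unprecedented as a whole, and several exits compete: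
- Hock/Criegee fragmentation of the C14–C15 bond to aldehydes.
- Ionisation through the rotamer that gives the trans-oxirane, which cannot ring-close and ends as an allylic chloride or, by loss of H-10, as an epoxy-triene.
- Mesylate instead of chloride at C18, the C17 epimer, or 6-endo closure.

The fallback changes how the chloride is delivered. It sets out from 3, which is converted with phosgene (toluene solution, excess) and exactly one equivalent of pyridine in Et2O/pentane at −78 °C into the peroxychloroformate F3. Pyridinium chloride is filtered off cold and excess phosgene is stripped cold. F3 is then left to ionise in CH2Cl2 from −78 to 0 °C with no base and no external nucleophile. The O–O heterolysis and cyclisation are the same, but the leaving group is chlorocarbonate, which loses CO2 and releases chloride only after the cation has formed, inside the ion pair and on the ring face that carries C18 (as in the SNi-type collapse of chloroformates). This removes free chloride, mesylate and base from the ionisation stage. It is equally untested and comes back to the route at 6.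

Step 1 is known chemistry but can fail in practice through over-oxygenation to dihydroperoxides, enzyme batch variation and poor oxygen transfer on scale. The fallback replaces the enzyme by a chemical ene reaction followed by resolution. It sets out from 1, which is photo-oxygenated (rose bengal, O2, visible light, MeOH, 0 °C; Schenck ene reaction of singlet oxygen). This gives all regioisomeric hydroperoxides. The racemic 15-hydroperoxy acid F1, recognisable by its conjugated 11Z,13E-diene (234 nm), is isolated by normal-phase HPLC and resolved on a polysaccharide chiral phase. The 15S enantiomer is 2, where the route is rejoined. This is wasteful (a few percent at best) but enzyme-free.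

Step 2 is the least risky. Possible problems are partial O-methylation of the OOH group, loss of the hydroperoxide during concentration, and the hazard of diazomethane. The fallback reverses the order of esterification and oxygenation. It sets out from 1, which is esterified first (MeOH, cat. AcCl, room temperature) to methyl eicosapentaenoate F2. F2 is then oxygenated with a 15-lipoxygenase under ester-tolerant conditions (soybean enzyme with deoxycholate, or a reticulocyte-type 15-lipoxygenase that accepts esterified substrates) to give 3 directly, where the route is rejoined. The hydroperoxide then never meets a methylating agent.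

**Further compounds**
F1 | step 1 | rac-(5Z,8Z,11Z,13E,17Z)-15-hydroperoxyicosa-5,8,11,13,17-pentaenoic acid (15RS) | CC/C=C\CC(OO)/C=C/C=C\C/C=C\C/C=C\CCCC(=O)O
F2 | step 2 | methyl (5Z,8Z,11Z,14Z,17Z)-icosa-5,8,11,14,17-pentaenoate | CC/C=C\C/C=C\C/C=C\C/C=C\C/C=C\CCCC(=O)OC
F3 | step 3 | methyl (5Z,8Z,11Z,13E,15S,17Z)-15-[(chlorocarbonyl)peroxy]icosa-5,8,11,13,17-pentaenoate | CC/C=C\C[C@H](OOC(Cl)=O)/C=C/C=C\C/C=C\C/C=C\CCCC(=O)OC
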